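## Structural features

- The target is a tropone in which six of the seven ring carbons are substituted. Its ring carbons are called T1–T7 here: T1 carries CO2Me, T2 a methyl, T3 a hydrogen, T4 and T5 are the fusion carbons, T6 carries a methyl and T7 is the carbonyl.
- T4–T5 is shared with a 2,3-dihydrofuran (O on T5, C11H2 on T4) whose sp3 carbon is the spiro carbon C9 of a cyclohexane, ring B of a 3,4-seco-drimane.
- Ring A is open: C5 carries C(CH3)2OH and C10 carries CH2CH2CO2H. This is the pattern left by Baeyer–Villiger cleavage and hydrolysis of a 4,4-dimethyl-3-ketone, so a closed trans-decalin can be carried almost to the end.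
- Four stereocentres are contiguous around ring B (C5–C10–C9–C8). H5 is anti to the C10 methyl; the spiro oxygen is anti and C11 syn; the C8 methyl is syn, so it is 1,3-diaxial to the C10 methyl.
- Fragile groups in the target are the vinylogous-ester ether at T5 and the methyl ester (both exposed to hydroxide) and the tertiary alcohol beside a free acid. On the way there are a cyclic enol ether, a Fischer carbene complex and a ketal.
- The real difficulty is twofold: the oxygenated quaternary C9 sits between quaternary C10 and a C8 whose methyl is the less stable epimer, and the tropone must be assembled with a fixed substituent order.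
- The key step exploits the O–T5–T4–C11H2 unit, which is the ring of a 2-oxacyclopentylidene carbene. With an exocyclic methylene on its α-carbon, the carbene carbon, α-carbon and methylene become T5, T4 and T3, and T6, T7, T1, T2 are the backbone of a 2-silyloxydiene ester.

## Logic of the disconnections

- **32 ⇒ 31.** The acyl C3–O bond of the seven-membered lactone is cut. Acid and tertiary carbinol then come from one functional group and ring A is closed again. The forward hydrolysis must open the lactone faster than it touches the hindered T1 methyl ester or the T5–O vinylogous ester.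
- **31 ⇒ 30.** The ring oxygen between C3 and C4 is removed (Baeyer–Villiger retron). This gives a plain 4,4-dimethyl-3-ketone on a trans-decalin. The forward step needs migration of the quaternary C4 and an oxidant that spares the tropone.
- **30 ⇒ 29 ⇒ 27.** The ketone is masked as a dioxolane, and the tropone is reduced by four hydrogens to a cycloheptadiene silyl enol ether. The gain is a ring that an annulation can build; its two CHMe centres need not be controlled. The forward step needs two dehydrogenations that stop at the aromatic stage.
- **27 ⇒ 21 + 25 (via 26).** The T5–T6 and T2–T3 bonds are cut. This is the only cut that divides the seven-membered ring into a three-carbon piece already attached to the spiro ether and a four-carbon piece carrying ester, oxygen and both methyls. The forward step must choose the silyl enol ether alkene of 25, must form the cis-divinylcyclopropane, and must not add 25 across the exocyclic methylene in a Diels–Alder sense.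
- **25 ⇒ 24 ⇒ 22 + 23.** The O–Si bond and then the ethylidene C=C are cut. This leads to a commercial keto ester and acetaldehyde. Enolisation must occur at the ethyl CH2, and the ethylidene methyl must be cis to the ester so that it points outward in the Cope transition state.
- **21 ⇒ 19 (via 20).** The exocyclic C=C (T4=T3) is cut. The parent cyclic carbene has only one acidic CH2, so the forward step is a one-carbon alkylation and elimination.
- **19 ⇒ 16 + 17 (via 18).** The O–T5 bond and the Cr=C bond are cut. The carbene ring unfolds to a homopropargylic tertiary alcohol and Cr(CO)6. The forward step needs the alkyne-to-vinylidene shift and 5-membered closure by the tertiary hydroxyl.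
- **16 ⇒ 14 + 15.** The C11–C(alkyne) bond is cut. The spiro C–O bond and its configuration are therefore fixed before any tropone carbon is added. The forward step is an SN2 opening at a hindered primary carbon.
- **14 ⇒ 13.** The C9–O and C11–O bonds are cut. Carbon nucleophiles add to a C9 ketone anti to the C10 methyl, which would put carbon where oxygen is needed. Oxygen is therefore delivered to the 9(11)-alkene from that open face.
- **13 ⇒ 10 (via 11, 12).** The C8–H bond is cut with allylic transposition. The axial C8 methyl cannot come from enolate alkylation or equilibration, which give the equatorial epimer. It is set by intramolecular hydrogen delivery to C8 on the face anti to the C10 methyl, which also creates the exocyclic alkene.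
- **10 ⇒ 9 ⇒ 8 ⇒ 7 ⇒ 6.** The C9–C11 bond (carbonylation of an enol triflate) and the C8–CH3 bond (enolate methylation) are cut. C8 is the only enolisable position of 6, so regiochemistry is automatic, and the C8 configuration of 7 is irrelevant.
- **6 ⇒ 5 ⇒ 4.** A redox and ketal relay distinguishes the two carbonyls: C9 is an alcohol while C3 is ketalised.
- **4 ⇒ 3 ⇒ 2 ⇒ 1.** The C4 methyl bonds and the C5–H bond are cut. Reductive alkylation of a thiomethylated enone sets the gem-dimethyl group and the trans ring fusion in one operation. The C9 ketone is first reduced so that it survives.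

## Other disconnections considered

**Alternative 1:** Biomimetic epoxy-polyene cascade.
- Cut: C4–C5, C9–C10 and the C9–O ether bond, taking the ring-A-closed 3-hydroxy spiro tropone A2 back to the acyclic (E,E)-epoxyfarnesyl hydroxytropone A1.
- Forward key step: SnCl4 would ionise the epoxide of A1, chair–chair cyclisation would build rings A and B, the C8 cation would be relayed to C9 by a 1,2-hydride shift, and the hydroxytropone oxygen would close the dihydrofuran.
- In its favour: one operation sets C5, C10, C9, C8 and the C3 carbinol from a single epoxide stereocentre. The migrating hydride arrives at C8 anti to the C10 methyl, so the axial C8 methyl is a consequence of the mechanism. On this point it is better than the chosen plan, which needs a dedicated transposition (step 10). It uses no stoichiometric transition metal.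
- Against it here: the C8 cation has exits that should be faster than the hydride shift, namely direct capture by oxygen to close a six-membered ether and simple proton loss. The hydroxytropone is a chelating Lewis base for SnCl4 and an ambident nucleophile. The tropone must still be made and C-farnesylated regioselectively before the cascade.
- Comparison: on structure it is equal or better, since the whole stereotetrad is set at once. On mechanism it is less controllable, a cation with several terminations against a pericyclic sequence whose connectivity is fixed by the partners. On step economy it is better, if the termination can be steered. The endgame from A2 (oxidation, Baeyer–Villiger, hydrolysis) is equal in length to the chosen one.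

**Alternative 2:** Hetero [8+2] cycloaddition.
- Cut: T4–C11 and C9–O, giving the hydroxytropone ester A3 and the exocyclic alkene A4 (the ring A ketone analogue of 13).
- Forward key step: with Sc(OTf)3 the keto tautomer of A3 would add across the methylene of A4 to give cycloadduct A5; one dehydrogenation would then give the tropone.
- In its favour: it is convergent and catalytic and needs no chromium. The terpenoid partner requires no epoxide, alkyne, carbene or methylenation, and only one dehydrogenation follows. On step economy after the union it is better than the chosen plan.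
- Against it here: an unactivated 1,1-disubstituted alkene is a poor 2π partner. Under a Lewis acid the union is likely stepwise through a C9 cation, where a hydride shift from C8 or proton loss would scramble the hard-won axial C8 methyl. A3 is a pentasubstituted hydroxytropone that needs its own synthesis, whereas the chosen plan builds the tropone during the union.
- Comparison: on structure the spiro C–O bond is made in the key step instead of before it, which is less safe for the C9 and C8 configurations. On mechanism it is a cationic addition against a carbene/sigmatropic sequence. On overall step count it is equal only if A3 is short to make.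

**Alternative 3:** Intramolecular Büchner ring expansion.
- Cut: T4–T5 and T3–T4, i.e. removal of the carbene carbon T4 from the seven-membered ring of the furanone-fused methoxycycloheptatriene A7, leading to the aryl ether diazoketone A6.
- Forward key step: Rh2(OAc)4 would add the carbenoid to the ipso and unsubstituted ortho carbons of A6, and norcaradiene opening would give A7.
- In its favour: it is catalytic in rhodium, which is better than stoichiometric chromium. The reaction class is dependable, and the substituent order of the seven-membered ring is preinstalled on a benzene ring, where regiocontrol is easy; this is equal or better than the chosen plan.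
- Against it here: A6 needs a tertiary alkyl aryl ether and a carboxyl-derived diazoketone on the same hindered C9, with oxygen on the correct face, and no gentle construction of that quaternary α-aryloxy acid is evident. The carbenoid has competing C–H insertion paths. In A7, C11 is a ketone that must be deoxygenated next to the spiro centre, and the enol methyl ether must be unmasked and the ring dehydrogenated.
- Comparison: on structure the C9–O bond is also fixed before the ring is made (equal). On mechanism it is well precedented (equal or better). On step economy it is worse, because of the C11 deoxygenation and the difficult precursor.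

Key step: step 17

**Remarks**

- Locants: terpenoid carbons follow drimane numbering (C4 gem-dimethyl, C5 ring-fusion CH, C8 CHMe, C9 spiro carbon, C10 angular carbon, C11 the CH2 on C9). T1–T7 are the tropone carbons as defined above. "Syn" and "anti" refer to the face of the C10 methyl.
- The quaternary carbon of (R)-Wieland–Miescher ketone maps onto C10 of the target with the required configuration; the saturated ketone becomes C9 and the enone carbonyl C3.
- Compound 27 is drawn with the two ring methyls cis. This is the relative configuration that a stereospecific cyclopropanation of the (Z)-enol ether followed by a boat Cope rearrangement predicts; a trans drawing would not fit that mechanism.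
- Methylating the C9-ketone enolate and then methylenating and epoxidising would give the C8 epimer of the target, and a sulfur ylide on the C9 ketone would give the C9 epimer. Steps 7–11 are designed to avoid both.

## Route

Step 1
Reactants: 1 (R)-(−)-Wieland–Miescher ketone
Product: 2 (4aR,5R)-5-hydroxy-4a-methyl-4,4a,5,6,7,8-hexahydronaphthalen-2(3H)-one
Conditions: NaBH4 (0.3 equiv), EtOH, −10 °C
Reagents that add atoms: none
Why: Chemoselective borohydride reduction of the saturated ketone, which is more electrophilic than the conjugated one; hydride adds anti to the angular methyl to give the equatorial alcohol, a centre that is erased in step 5.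

Step 2
Reactants: 2 hydroxy enone
Product: 3 (4aR,5R)-5-hydroxy-4a-methyl-1-[(phenylsulfanyl)methyl]-4,4a,5,6,7,8-hexahydronaphthalen-2(3H)-one
Conditions: PhSH, 37% aq. CH2O, Et3N, EtOH, 80 °C
Reagents that add atoms: thiophenol Sc1ccccc1; formaldehyde C=O
Why: Kirk–Petrow thiomethylation: the dienolate of the enone is hydroxymethylated at its α-carbon (C4) and the derived methylene dienone is trapped by thiolate, which installs the future C4 methyl carbon regioselectively.

Step 3
Reactants: 3 phenylthiomethyl enone
Product: 4 trans-fused 9-hydroxy-4,4,10-trimethyldecalin-3-one (H5 anti, 9-OH syn)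
Conditions: Li (6 equiv), NH3(l)/THF, −78 → −33 °C; MeI, −78 °C → rt; NH4Cl
Reagents that add atoms: iodomethane CI
Why: Stork reductive alkylation: dissolving-metal reduction cleaves the C–S bond and reduces the enone, C5 is protonated anti to the angular methyl (trans-decalin, the free hydroxyl serving as proton source), and the regiospecific C3–C4 enolate is C-methylated to the gem-dimethyl ketone while the lithium alkoxide should be too poor a nucleophile to be O-methylated.

Step 4
Reactants: 4 hydroxy ketone
Product: 5 9-hydroxy-3,3-(ethylenedioxy)-4,4,10-trimethyl-trans-decalin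
Conditions: HOCH2CH2OH, p-TsOH (cat.), benzene, reflux, Dean–Stark
Reagents that add atoms: ethylene glycol OCCO
Why: Acid-catalysed ketalisation driven by water removal; the only ketone is C3 and the secondary alcohol is inert.

Step 5
Reactants: 5 ketal alcohol
Product: 6 3,3-(ethylenedioxy)-4,4,10-trimethyl-trans-decalin-9-one
Conditions: (n-Pr4N)RuO4 (5 mol %), N-methylmorpholine N-oxide, 4 Å MS, CH2Cl2, rt
Reagents that add atoms: none
Why: Ley–Griffith oxidation under neutral conditions, which the dioxolane tolerates; the two carbonyls of 1 are now differentiated.

Step 6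
Reactants: 6 ketone
Product: 7 3,3-(ethylenedioxy)-4,4,8,10-tetramethyl-trans-decalin-9-one (8-methyl anti drawn)
Conditions: LiN(i-Pr)2, THF, −78 °C; MeI, −78 → 0 °C
Reagents that add atoms: iodomethane CI
Why: Enolate alkylation; C8 is the only enolisable position because C10 is quaternary, and the C8 configuration is irrelevant since step 7 makes C8 trigonal.

Step 7
Reactants: 7 methyl ketone
Product: 8 3,3-(ethylenedioxy)-4,4,8,10-tetramethyl-Δ8(9)-octalin-9-yl trifluoromethanesulfonate
Conditions: KN(SiMe3)2, THF, −78 → 0 °C; PhNTf2
Reagents that add atoms: N-phenylbis(trifluoromethanesulfonimide) O=S(=O)(N(c1ccccc1)S(=O)(=O)C(F)(F)F)C(F)(F)F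
Why: O-sulfonylation of the only possible (tetrasubstituted) enolate gives the enol triflate.

Step 8
Reactants: 8 enol triflate
Product: 9 methyl 3,3-(ethylenedioxy)-4,4,8,10-tetramethyl-Δ8(9)-octalin-9-carboxylate
Conditions: Pd(OAc)2 (5 mol %), Ph2P(CH2)3PPh2, CO (1 atm), MeOH, Et3N, DMF, 70 °C
Reagents that add atoms: carbon monoxide [C-]#[O+]; methanol CO
Why: Palladium-catalysed alkoxycarbonylation of a vinyl triflate (oxidative addition, CO insertion, methanolysis) attaches C11 to C9; the small CO ligand copes with the hindered position.

Step 9
Reactants: 9 unsaturated ester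
Product: 10 [3,3-(ethylenedioxy)-4,4,8,10-tetramethyl-Δ8(9)-octalin-9-yl]methanol
Conditions: i-Bu2AlH (2.5 equiv), CH2Cl2, −78 °C; aq. KNaC4H4O6
Reagents that add atoms: none
Why: 1,2-Reduction of the conjugated ester to the primary allylic alcohol; the ketal is inert to the hydride.

Step 10
Reactants: 10 allylic alcohol
Product: 13 9-methylene decalin ketal (8-methyl syn to the C10 methyl), via N-allyl sulfonylhydrazine 11 (not isolated), via allylic diazene 12 (not isolated)
Conditions: 2-O2NC6H4SO2NHNH2, PPh3, EtO2CN=NCO2Et, THF/N-methylmorpholine, −30 °C → rt
Reagents that add atoms: none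
Why: Reductive allylic transposition by Mitsunobu N-alkylation of the sulfonylhydrazide, loss of sulfinic acid and retro-ene loss of N2 from the diazene; the hydrogen is delivered intramolecularly to C8 on the face anti to the axial C10 methyl, which makes the exocyclic alkene and sets the axial C8 methyl at a centre that can no longer epimerise.

Step 11
Reactants: 13 exocyclic alkene
Product: 14 9,11-epoxide (spiro-oxirane, oxygen anti to the C8 and C10 methyls)
Conditions: mCPBA, NaHCO3, CH2Cl2, 0 °C
Reagents that add atoms: 3-chloroperoxybenzoic acid O=C(OO)c1cccc(Cl)c1
Why: Prilezhaev epoxidation; the syn face of the alkene is shielded by two axial methyls, so oxygen is delivered axially from the anti face and sets C9.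

Step 12
Reactants: 14 spiro-epoxide, 15 lithium acetylide–ethylenediamine complex
Product: 16 9-hydroxy-9-(prop-2-yn-1-yl)-3,3-(ethylenedioxy)-4,4,8,10-tetramethyl-trans-decalin (OH anti)
Conditions: LiC≡CH·H2NCH2CH2NH2 (5 equiv), DMSO, 25 → 45 °C; aq. NH4Cl
Reagents that add atoms: none
Why: SN2 opening of the epoxide at its primary carbon by a small linear nucleophile; the C9–O bond is not touched, so the C9 configuration is retained.

Step 13
Reactants: 16 alkynol, 17 chromium hexacarbonyl
Product: 19 spiro 2-oxacyclopentylidene pentacarbonylchromium complex, via chromium vinylidene complex 18 (not isolated)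
Conditions: Cr(CO)6, hν, THF, rt, giving Cr(CO)5(THF); then 16, THF, rt, dark
Reagents that add atoms: none
Why: Alkynol cycloisomerisation at a Cr(CO)5 fragment: the π-bound terminal alkyne rearranges to the vinylidene, and the tertiary hydroxyl adds to its electrophilic α-carbon with proton transfer to the β-carbon, closing the five-membered cyclic alkoxycarbene.

Step 14
Reactants: 19 cyclic carbene complex
Product: 21 alpha-methylene spiro 2-oxacyclopentylidene pentacarbonylchromium complex, via methoxymethyl carbene complex 20 (not isolated)
Conditions: n-BuLi, THF, −78 °C; ClCH2OMe, −78 → 0 °C; basic Al2O3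
Reagents that add atoms: chloromethyl methyl ether COCCl
Why: The CH2 next to the carbene carbon is as acidic as a 1,3-dicarbonyl CH2 and is the only such position; its anion is alkylated by the reactive chloromethyl ether, and E1cB loss of methanol on basic alumina gives the exocyclic methylene without releasing an amine that could attack the carbene.

Step 15
Reactants: 22 methyl 3-oxopentanoate, 23 acetaldehyde
Product: 24 methyl (2Z)-2-propanoylbut-2-enoate
Conditions: piperidine (cat.), AcOH (cat.), 4 Å MS, CH2Cl2, −10 → 0 °C
Reagents that add atoms: none
Why: Knoevenagel condensation; the isomer with the methyl cis to the ester is separated for use, and the other isomer would lead to the same tropone, only through a slower Cope step.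

Step 16
Reactants: 24 alkylidene keto ester
Product: 25 methyl (2Z,3Z)-3-[(tert-butyldimethylsilyl)oxy]-2-ethylidenepent-3-enoate
Conditions: TBSOTf, Et3N, CH2Cl2, −78 → 0 °C
Reagents that add atoms: tert-butyldimethylsilyl trifluoromethanesulfonate CC(C)(C)[Si](C)(C)OS(=O)(=O)C(F)(F)F
Why: Soft enolisation: O-silylation of the ketone and deprotonation of the adjacent ethyl CH2 at low temperature should give the cross-conjugated (Z)-silyl enol ether in preference to vinylogous deprotonation of the ethylidene methyl.

Step 17
Reactants: 21 alpha-methylene carbene complex, 25 silyloxydiene ester (3 equiv)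
Product: 27 dihydrofuran-fused cycloheptadiene silyl enol ether (ring A ketal; ring methyls cis), via cis-divinylcyclopropane 26 (not isolated)
Conditions: toluene, CO (1 atm), 25 → 80 °C, dark
Reagents that add atoms: none
Why: The electrophilic carbene carbon of 21 (zerovalent chromium) is attacked by the nucleophilic CHMe terminus of the silyl enol ether of 25 and closes onto the silyloxy carbon, giving cyclopropane 26 and a Cr(CO)5 fragment that CO converts to Cr(CO)6. In 26 the exocyclic C=CH2 of the oxacycle and the ester-bearing alkene sit cis on the three-membered ring, so a Cope rearrangement through a boat transition state breaks the bond between the former carbene carbon and the silyloxy carbon and joins the exocyclic CH2 (T3) to the CHMe terminus of the unsaturated ester (T2). The closest known reaction type is the [4+3] annulation of alkenyl alkoxycarbene complexes of chromium with 2-silyloxy and 2-amino dienes by cyclopropanation and divinylcyclopropane rearrangement; the exocyclic alkenyl unit of a cyclic carbene and an ester on the diene are new variations within it. The seven-membered ring is closed by a [3,3]-sigmatropic ring expansion (T5–T6 from the cyclopropanation, T2–T3 from the Cope step), not by an end-to-end cyclisation, and the oxacycle with its spiro C–O bond is a spectator. Of the two new CHMe centres, T6 is fixed by stereospecific cyclopropanation of the (Z)-enol ether, which places its methyl trans to both vinyl groups, and T2 by the boat geometry together with the ester alkene geometry, so the methyls should be cis; their relation to the spiro centre is not controlled and does not matter because both centres are erased in step 18. The step needs the carbene to choose the electron-rich silyl enol ether alkene over the electron-poor ester alkene, which the polarity match secures, and it needs cyclopropanation at the carbene carbon to outrun Diels–Alder addition across the activated methylene; chromium, a non-coordinating solvent, a CO atmosphere and the methyl groups on both diene termini are chosen to favour the former.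

Step 18
Reactants: 27 cycloheptadiene silyl enol ether
Product: 29 spiro dihydrofuran-fused tropone (ring A ketal), via dihydrotropone 28 (not isolated)
Conditions: DDQ (2.5 equiv), 2,4,6-collidine, benzene, 25 → 60 °C; aq. NaHCO3
Reagents that add atoms: none
Why: DDQ abstracts hydride from T2 (allylic to the silyl enol ether) and the silyl group is lost to give the enone, then a second hydride abstraction at the doubly allylic T3 with proton loss from T6 aromatises the ring; the tropone is the thermodynamic sink, the spiro carbon prevents oxidation of the dihydrofuran to a furan, and both CHMe centres disappear.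

Step 19
Reactants: 29 tropone ketal
Product: 30 spiro dihydrofuran-fused tropone with ring A 3-ketone
Conditions: 1 M HCl, THF, rt
Reagents that add atoms: water O
Why: Acid hydrolysis of the dioxolane; the tropone, the methyl ester and the spiro ether are stable to dilute acid now that the cyclic enol ether has become part of the aromatic ring.

Step 20
Reactants: 30 tropone ketone
Product: 31 ring A ε-lactone (4-oxa-A-homo-3-one)
Conditions: mCPBA, NaHCO3, CH2Cl2, rt
Reagents that add atoms: 3-chloroperoxybenzoic acid O=C(OO)c1cccc(Cl)c1
Why: Baeyer–Villiger oxidation; the quaternary C4 migrates in preference to the C2 methylene, which puts oxygen between C3 and C4, and the acceptor-substituted tropone double bonds should be poor partners for the electrophilic peracid.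

Step 21
Reactants: 31 lactone
Product: 32 CNP0448476.4
Conditions: LiOH (1.5 equiv), THF/H2O, 0 °C; dilute HCl to pH 4
Reagents that add atoms: lithium hydroxide [Li+].[OH-]
Why: Saponification of the strained ε-lactone at its unhindered acyl carbon should be much faster than attack on the T1 methyl ester, which is flanked by T7 and T2, or on T5; the tertiary alcohol and the acid do not re-close a seven-membered lactone under the mild work-up.

## Compound list

1 | (R)-(−)-Wieland–Miescher ketone, (8aR)-8a-methyl-3,4,8,8a-tetrahydronaphthalene-1,6(2H,7H)-dione | C[C@@]12CCC(=O)C=C1CCCC2=O | starting material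
2 | (4aR,5R)-5-hydroxy-4a-methyl-4,4a,5,6,7,8-hexahydronaphthalen-2(3H)-one (OH syn to the angular methyl) | C[C@@]12CCC(=O)C=C1CCC[C@H]2O | intermediate
3 | (4aR,5R)-5-hydroxy-4a-methyl-1-[(phenylsulfanyl)methyl]-4,4a,5,6,7,8-hexahydronaphthalen-2(3H)-one | C[C@@]12CCC(=O)C(CSc3ccccc3)=C1CCC[C@H]2O | intermediate
4 | trans-fused 9-hydroxy-4,4,10-trimethyldecalin-3-one (H5 anti, OH syn) | O[C@@H]1CCC[C@H]2[C@@]1(C)CCC(=O)C2(C)C | intermediate
5 | 9-hydroxy-3,3-(ethylenedioxy)-4,4,10-trimethyl-trans-decalin | O[C@@H]1CCC[C@H]2[C@@]1(C)CCC3(OCCO3)C2(C)C | intermediate
6 | 3,3-(ethylenedioxy)-4,4,10-trimethyl-trans-decalin-9-one | O=C1CCC[C@H]2[C@@]1(C)CCC3(OCCO3)C2(C)C | intermediate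
7 | 3,3-(ethylenedioxy)-4,4,8,10-tetramethyl-trans-decalin-9-one (8-methyl anti, equatorial; C8 epimer also usable) | O=C1[C@@H](C)CC[C@H]2[C@@]1(C)CCC3(OCCO3)C2(C)C | intermediate
8 | 3,3-(ethylenedioxy)-4,4,8,10-tetramethyl-Δ8(9)-octalin-9-yl trifluoromethanesulfonate | O=S(=O)(OC1=C(C)CC[C@H]2[C@@]1(C)CCC3(OCCO3)C2(C)C)C(F)(F)F | intermediate
9 | methyl 3,3-(ethylenedioxy)-4,4,8,10-tetramethyl-Δ8(9)-octalin-9-carboxylate | COC(=O)C1=C(C)CC[C@H]2[C@@]1(C)CCC3(OCCO3)C2(C)C | intermediate
10 | [3,3-(ethylenedioxy)-4,4,8,10-tetramethyl-Δ8(9)-octalin-9-yl]methanol | OCC1=C(C)CC[C@H]2[C@@]1(C)CCC3(OCCO3)C2(C)C | intermediate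
11 | N-allyl-N-(2-nitrobenzenesulfonyl)hydrazine from 10 (C11–N bond) | NN(CC1=C(C)CC[C@H]2[C@@]1(C)CCC3(OCCO3)C2(C)C)S(=O)(=O)c1ccccc1[N+](=O)[O-] | intermediate
12 | allylic monoalkyl diazene (C11–N=NH) | N=NCC1=C(C)CC[C@H]2[C@@]1(C)CCC3(OCCO3)C2(C)C | intermediate
13 | 3,3-(ethylenedioxy)-4,4,8,10-tetramethyl-9-methylene-trans-decalin (8-methyl syn, axial) | C=C1[C@H](C)CC[C@H]2[C@@]1(C)CCC3(OCCO3)C2(C)C | intermediate
14 | 9,11-epoxide of 13 (spiro-oxirane, oxygen anti, C11 syn) | C1O[C@]12[C@H](C)CC[C@H]3[C@@]2(C)CCC4(OCCO4)C3(C)C | intermediate
15 | lithium acetylide–ethylenediamine complex | [Li+].[C-]#C.NCCN | starting material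
16 | 9-hydroxy-9-(prop-2-yn-1-yl)-3,3-(ethylenedioxy)-4,4,8,10-tetramethyl-trans-decalin (OH anti, 8-methyl syn) | C#CC[C@]1(O)[C@H](C)CC[C@H]2[C@@]1(C)CCC3(OCCO3)C2(C)C | intermediate
17 | chromium hexacarbonyl, Cr(CO)6 | O=C=[Cr](=C=O)(=C=O)(=C=O)(=C=O)=C=O | starting material
18 | pentacarbonylchromium vinylidene complex of 16 | O[C@@]1(CC=C=[Cr](=C=O)(=C=O)(=C=O)(=C=O)=C=O)[C@H](C)CC[C@H]2[C@@]1(C)CCC3(OCCO3)C2(C)C | intermediate
19 | spiro 2-oxacyclopentylidene pentacarbonylchromium complex (ring A dioxolane) | C1C[C@]2(OC1=[Cr](=C=O)(=C=O)(=C=O)(=C=O)=C=O)[C@H](C)CC[C@H]3[C@@]2(C)CCC4(OCCO4)C3(C)C | intermediate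
20 | 3-(methoxymethyl) derivative of 19 (mixture at the new centre) | COCC1C[C@]2(OC1=[Cr](=C=O)(=C=O)(=C=O)(=C=O)=C=O)[C@H](C)CC[C@H]3[C@@]2(C)CCC4(OCCO4)C3(C)C | intermediate
21 | alpha-methylene spiro 2-oxacyclopentylidene pentacarbonylchromium complex (ring A dioxolane) | C=C1C[C@]2(OC1=[Cr](=C=O)(=C=O)(=C=O)(=C=O)=C=O)[C@H](C)CC[C@H]3[C@@]2(C)CCC4(OCCO4)C3(C)C | intermediate
22 | methyl 3-oxopentanoate | CCC(=O)CC(=O)OC | starting material
23 | acetaldehyde | CC=O | starting material
24 | methyl (2Z)-2-propanoylbut-2-enoate | C/C=C(/C(=O)CC)C(=O)OC | intermediate
25 | methyl (2Z,3Z)-3-[(tert-butyldimethylsilyl)oxy]-2-ethylidenepent-3-enoate | C/C=C(\O[Si](C)(C)C(C)(C)C)/C(C(=O)OC)=C/C | intermediate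
26 | cis-divinylcyclopropane from 21 and 25 (cyclopropane centres as formed, vinyl groups cis) | C=C1C[C@]2(OC13C(C)C3(O[Si](C)(C)C(C)(C)C)/C(C(=O)OC)=C/C)[C@H](C)CC[C@H]4[C@@]2(C)CCC5(OCCO5)C4(C)C | intermediate
27 | dihydrofuran-fused cycloheptadiene silyl enol ether, ring A dioxolane (ring methyls cis; one of two facial diastereomers drawn) | COC(=O)C1=C(O[Si](C)(C)C(C)(C)C)[C@H](C)C2=C(C[C@@H]1C)C[C@]3(O2)[C@H](C)CC[C@H]4[C@@]3(C)CCC5(OCCO5)C4(C)C | intermediate
28 | dihydrotropone (T7 ketone, T1=T2 and T4=T5 double bonds, T6 CHMe as mixture) | COC(=O)C1=C(C)CC2=C(O[C@@]3(C2)[C@H](C)CC[C@H]4[C@@]3(C)CCC5(OCCO5)C4(C)C)C(C)C1=O | intermediate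
29 | spiro dihydrofuran-fused tropone, ring A dioxolane | COC(=O)c1c(C)cc2c(c(C)c1=O)O[C@@]1(C2)[C@H](C)CC[C@H]3[C@@]1(C)CCC4(OCCO4)C3(C)C | intermediate
30 | spiro dihydrofuran-fused tropone, ring A 3-ketone | COC(=O)c1c(C)cc2c(c(C)c1=O)O[C@@]1(C2)[C@H](C)CC[C@H]3[C@@]1(C)CCC(=O)C3(C)C | intermediate
31 | ring A ε-lactone (oxygen between C3 and C4) | COC(=O)c1c(C)cc2c(c(C)c1=O)O[C@@]1(C2)[C@H](C)CC[C@H]3[C@@]1(C)CCC(=O)OC3(C)C | intermediate
32 | CNP0448476.4 (seco acid with tertiary carbinol) | COC(=O)c1c(C)cc2c(c(C)c1=O)O[C@@]1(C2)[C@H](C)CC[C@H](C(C)(C)O)[C@@]1(C)CCC(=O)O | target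

## Step count and least certain steps

Total: 21 steps. Longest linear sequence: 19 steps (steps 1–14 and 17–21); the diene branch is steps 15–16.

**Step 17 (key step).**
- What may go wrong: Diels–Alder addition of the diene across the exocyclic methylene, which the carbene makes a strong dienophile and for which 25 can reach an s-cis shape. Two further risks are cyclopropanation to the trans-divinyl isomer, which cannot rearrange, and sluggish attack by the hindered, ester-deactivated enol ether.
- Fallback (from 16 and 22, back to the route at 29): a rhodium-carbenoid cyclopropanation/Cope [4+3] in which the dihydrofuran carries the diene.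
  - Alkynol 16 is cycloisomerised (Mo(CO)6 cat., Et3N, Et2O, hν) to the spiro 2,3-dihydrofuran F1.
  - Vilsmeier–Haack formylation (POCl3, DMF; aq. NaOAc) at the enol-ether β-carbon gives the 3-formyl dihydrofuran F2.
  - Wittig reaction (EtPPh3Br, KN(SiMe3)2) gives the (Z)-propenyl dihydrofuran diene F3.
  - Keto ester 22 is converted by diazo transfer (4-acetamidobenzenesulfonyl azide, Et3N) into methyl 2-diazo-3-oxopentanoate F4, and by TBSOTf/Et3N into the siloxyvinyl diazoacetate F5.
  - Rh2(O2CCMe3)4-catalysed decomposition of F5 with F3 (hexane, then toluene at 80 °C) should cyclopropanate the less substituted cis alkene; Cope rearrangement then gives the isomeric cycloheptadiene silyl enol ether F6.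
  - DDQ as in step 18 should take F6 to 29.

**Step 10.**
- What may go wrong: poor facial selectivity in the hydrogen delivery to C8, or failure of the Mitsunobu alkylation at an allylic alcohol beside a quaternary carbon (elimination to a diene).
- Fallback (from 10, back at 13): formylation (HCO2H/Ac2O, pyridine) gives the allylic formate F7. Pd(OAc)2/n-Bu3P in THF at 65 °C then forms the π-allyl complex on the face anti to the C10 methyl and transfers hydride from the metal to the more substituted terminus C8 with loss of CO2.

**Step 12.**
- What may go wrong: slow substitution at the neopentyl-type epoxide carbon, so that base-induced isomerisation of the epoxide to an allylic alcohol takes over.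
- Fallback (from 13, back at 16): a more electrophilic cyclic sulfate.
  - Dihydroxylation (OsO4 cat., N-methylmorpholine N-oxide) from the anti face gives the 9,11-diol F8.
  - SOCl2/Et3N, then RuCl3 (cat.)/NaIO4, gives the cyclic sulfate F9.
  - LiC≡CH·H2NCH2CH2NH2 opens it at C11 to the tertiary hydrogen sulfate F10.
  - Catalytic H2SO4 with one equivalent of water in THF hydrolyses F10 to 16 with retention.

**Step 18.**
- What may go wrong: formation of stable adducts between DDQ and the silyl enol ether, or hydride abstraction from the C11 methylene next to the new tropone leading to over-oxidation.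
- Fallback (from 27, back at 29): Saegusa–Ito oxidation with Pd(OAc)2 in MeCN gives 28, which is isolated. A second dehydrogenation with Pd(O2CCF3)2/DMSO under O2 aromatises it. No new compound is involved.

**Step 20.**
- What may go wrong: epoxidation or oxidative cleavage of the tropone ring by the peracid before the hindered ketone reacts.
- Fallback (from 30, back at 31): the electrophilic peracid is replaced by a Lewis-acid-activated silyl peroxide (Me3SiOOSiMe3, SnCl4 cat., CH2Cl2, 0 °C), which oxidises ketones but does not epoxidise alkenes. No new compound is involved.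

## Further compounds

F1 | step 17 | spiro 2,3-dihydrofuran from 16 (ring A dioxolane) | C1=CO[C@@]2(C1)[C@H](C)CC[C@H]3[C@@]2(C)CCC4(OCCO4)C3(C)C
F2 | step 17 | 3-formyl spiro dihydrofuran | O=CC1=CO[C@@]2(C1)[C@H](C)CC[C@H]3[C@@]2(C)CCC4(OCCO4)C3(C)C
F3 | step 17 | 3-[(Z)-prop-1-enyl] spiro dihydrofuran diene | C/C=C\C1=CO[C@@]2(C1)[C@H](C)CC[C@H]3[C@@]2(C)CCC4(OCCO4)C3(C)C
F4 | step 17 | methyl 2-diazo-3-oxopentanoate | CCC(=O)C(=[N+]=[N-])C(=O)OC
F5 | step 17 | methyl (3Z)-2-diazo-3-[(tert-butyldimethylsilyl)oxy]pent-3-enoate | COC(=O)C(=[N+]=[N-])/C(O[Si](C)(C)C(C)(C)C)=C/C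
F6 | step 17 | isomeric cycloheptadiene silyl enol ether (T3=T4 alkene, sp3 T2, T5, T6 as mixture) | COC(=O)C1=C(O[Si](C)(C)C(C)(C)C)C(C)C2O[C@@]3(CC2=CC1C)[C@H](C)CC[C@H]4[C@@]3(C)CCC5(OCCO5)C4(C)C
F7 | step 10 | allylic formate of 10 | O=COCC1=C(C)CC[C@H]2[C@@]1(C)CCC3(OCCO3)C2(C)C
F8 | step 12 | 9,11-diol (9-OH anti) | OC[C@]1(O)[C@H](C)CC[C@H]2[C@@]1(C)CCC3(OCCO3)C2(C)C
F9 | step 12 | 9,11-cyclic sulfate | O=S1(=O)OC[C@]2(O1)[C@H](C)CC[C@H]3[C@@]2(C)CCC4(OCCO4)C3(C)C
F10 | step 12 | tertiary hydrogen sulfate of 16 | C#CC[C@]1(OS(=O)(=O)O)[C@H](C)CC[C@H]2[C@@]1(C)CCC3(OCCO3)C2(C)C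
F0 | step 18 | none | none
F0 | step 20 | none | none
A1 | alternative 1 | (E,E)-epoxyfarnesyl hydroxytropone ester | COC(=O)c1c(C)cc(C/C=C(\C)CC/C=C(\C)CC[C@H]2OC2(C)C)c(O)c(C)c1=O
A2 | alternative 1 | ring-A-closed 3-hydroxy spiro tropone | COC(=O)c1c(C)cc2c(c(C)c1=O)O[C@@]1(C2)[C@H](C)CC[C@H]3[C@@]1(C)CC[C@@H](O)C3(C)C
A3 | alternative 2 | hydroxytropone ester (T1 CO2Me, T2 Me, T5 OH, T6 Me, T7 C=O) | COC(=O)c1c(C)ccc(O)c(C)c1=O
A4 | alternative 2 | 9-methylene-4,4,8,10-tetramethyl-trans-decalin-3-one (8-methyl syn) | C=C1[C@H](C)CC[C@H]2[C@@]1(C)CCC(=O)C2(C)C
A5 | alternative 2 | dihydrofuran-fused hydroxycycloheptatriene cycloadduct | COC(=O)C1=C(O)C(C)=C2O[C@@]3(C[C@H]2C=C1C)[C@H](C)CC[C@H]4[C@@]3(C)CCC(=O)C4(C)C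
A6 | alternative 3 | aryl ether diazoketone on C9 | COC(=O)c1c(C)cc(O[C@@]2(C(=O)C=[N+]=[N-])[C@H](C)CC[C@H]3[C@@]2(C)CCC4(OCCO4)C3(C)C)c(C)c1OC
A7 | alternative 3 | furanone-fused methoxycycloheptatriene | COC(=O)C1=C(OC)C(C)=C2O[C@@]3(C(=O)[C@H]2C=C1C)[C@H](C)CC[C@H]4[C@@]3(C)CCC5(OCCO5)C4(C)C
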